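**Retrosynthetic overview**

1. Interflavan bond C4(upper)–C8(lower): cut to the 4-yl cation of a 2,3-cis-flavan-3,4-diol plus natural (−)-epicatechin, which is bought with all its rings and both stereocentres; attack anti to the 3-OH gives 4β.
2. Upper diol: its three stereocentres come in one operation from the flat ring C of 3,7,4'-trihydroxyflavone by enantioface-selective syn hydrogenation, the logic by which anthocyanidin reductase makes 2,3-cis units.
3. Ring C of that flavonol is closed as in flavonoid biosynthesis, by 6-endo oxa-Michael addition of the chalcone 2'-phenoxide, telescoped with aldol assembly and C3 oxygenation, from 2,4-dihydroxyacetophenone and 4-hydroxybenzaldehyde with no protecting groups.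
4. Ring order: only ring C of the upper unit is built (step 1); then the stereocentres (step 2); then the C4–C8 bond (step 3).

Assumption: the target is read as epiguibourtinidol-(4β→8)-epicatechin, upper unit (2R,3R,4R) (2,3-cis-3,4-trans), lower unit (2R,3R); the (R,R)-ligand in step 2 is taken to give the (2R,3R,4R)-diol, and its (S,S)-enantiomer is used instead if the measured sense is opposite.

Compounds are numbered in the order in which they enter the forward route.

**Step 1**
Reactants: 1 2,4-dihydroxyacetophenone; 2 4-hydroxybenzaldehyde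
Product: 5 3,7,4'-trihydroxyflavone, via isoliquiritigenin 3 (not isolated), via racemic trans-3,7,4'-trihydroxyflavanone 4 (not isolated)
Conditions: KOH (60% aq, 12 equiv), EtOH, 50 °C, 48 h; then MeOH/H2O, H2O2 (30% aq, 6 equiv), 0 °C → rt, 8 h; HCl to pH 3
Reagents that add atoms: hydrogen peroxide (OO)
Why: Claisen–Schmidt condensation gives chalcone 3, whose 2'-phenoxide closes ring C by the same 6-endo oxa-Michael addition that chalcone isomerase performs, and the resulting enolate is hydroxylated and dehydrogenated by H2O2 (Algar–Flynn–Oyamada reaction; no 6'-substituent, so flavonol rather than aurone), leaving a flat ring C with no stereocentre.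

**Step 2**
Reactants: 5 3,7,4'-trihydroxyflavone
Product: 8 (2R,3R,4R)-2-(4-hydroxyphenyl)chromane-3,4,7-triol, via flavonol tris(trimethylsilyl) ether 6 (not isolated), via silylated all-cis flavan-4-ol 7 (not isolated)
Conditions: (a) HMDS, cat. (NH4)2SO4, 110 °C, evaporate; (b) [Ru(cod)(2-methylallyl)2] (5 mol%), (R,R)-SINpEt·HBF4 (10 mol%), KOtBu (10 mol%), pre-mixed in hexane at 70 °C, then H2 (100 bar), hexane/toluene, 40 °C, 24 h; (c) MeOH, cat. K2CO3, 0 °C
Reagents that add atoms: none
Why: Proposed new method: ring C of the silylated flavonol is a vinylogous ester like that of a flavone, so the chiral Ru–NHC hydride should add H2 syn across C2=C3 from one enantioface and then reduce C4=O from the same face, setting C2, C3 and C4 all-cis in one operation (closest known reactions: Ru–NHC-catalysed asymmetric hydrogenation of flavones to cis-flavan-4-ols, and the racemic heterogeneous hydrogenation of flavonols to 2,3-cis-3,4-cis-flavan-3,4-diols); transient silylation prevents flavonolate chelation of Ru and makes the substrate hexane-soluble.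

SINpEt·HBF4 is 1,3-bis[(R)-1-(naphthalen-1-yl)ethyl]-4,5-dihydro-1H-imidazol-3-ium tetrafluoroborate. A C4 epimer of 8, if formed, is equally usable because C4 is ionised in step 3.

**Step 3**
Reactants: 8 (2R,3R,4R)-2-(4-hydroxyphenyl)chromane-3,4,7-triol; 9 (−)-epicatechin
Product: 11 epiguibourtinidol-(4β→8)-epicatechin (CNP0118995.2), via ring A quinone methide 10 (not isolated)
Conditions: 9 (4 equiv), 0.1 M HCl (aq, 10% EtOH), N2, 25 °C, 16 h; Sephadex LH-20 (EtOH), then C18 HPLC; excess 9 recovered
Reagents that add atoms: none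
Why: Acid ionises the benzylic C4–OH (assisted by the 7-OH and O1) to the flavan-4-yl cation, drawn as its neutral quinone methide 10, which is captured by C8 of the phloroglucinol ring A of epicatechin in a Friedel–Crafts-type condensation as in proanthocyanidin biosynthesis; attack anti to the axial 3-OH of the 2,3-cis unit sets C4 as 4β (4R, 3,4-trans), and C2 and C3 of both units are untouched.

Only water is released in step 3. The expected 4→8 : 4→6 ratio is about 3:1, and any product from the minor enantiomer of 8 is a separable diastereomer.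

**Compound list**

1 | 2,4-dihydroxyacetophenone | CC(=O)c1ccc(O)cc1O | starting material
2 | 4-hydroxybenzaldehyde | O=Cc1ccc(O)cc1 | starting material
3 | isoliquiritigenin, (E)-1-(2,4-dihydroxyphenyl)-3-(4-hydroxyphenyl)prop-2-en-1-one | O=C(/C=C/c1ccc(O)cc1)c1ccc(O)cc1O | intermediate (not isolated)
4 | racemic trans-3,7,4'-trihydroxyflavanone (drawn as the 2R,3R enantiomer) | O=C1c2ccc(O)cc2O[C@H](c2ccc(O)cc2)[C@H]1O | intermediate (not isolated)
5 | 3,7,4'-trihydroxyflavone | O=c1c(O)c(-c2ccc(O)cc2)oc2cc(O)ccc12 | intermediate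
6 | 3,7-bis(trimethylsilyloxy)-2-[4-(trimethylsilyloxy)phenyl]-4H-chromen-4-one | O=c1c(O[Si](C)(C)C)c(-c2ccc(O[Si](C)(C)C)cc2)oc2cc(O[Si](C)(C)C)ccc12 | intermediate (not isolated)
7 | (2R,3R,4R)-3,7-bis(trimethylsilyloxy)-2-[4-(trimethylsilyloxy)phenyl]chroman-4-ol (all-cis) | C[Si](C)(C)Oc1ccc([C@H]2Oc3cc(O[Si](C)(C)C)ccc3[C@@H](O)[C@H]2O[Si](C)(C)C)cc1 | intermediate (not isolated)
8 | (2R,3R,4R)-2-(4-hydroxyphenyl)chromane-3,4,7-triol (2,3-cis-3,4-cis) | Oc1ccc([C@H]2Oc3cc(O)ccc3[C@@H](O)[C@H]2O)cc1 | intermediate
9 | (−)-epicatechin, (2R,3R)-2-(3,4-dihydroxyphenyl)chromane-3,5,7-triol | Oc1cc(O)c2c(c1)O[C@H](c1ccc(O)c(O)c1)[C@H](O)C2 | starting material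
10 | (2R,3R)-3-hydroxy-2-(4-hydroxyphenyl)-2,3-dihydro-7H-chromen-7-one (ring A quinone methide, neutral form of the C4 cation) | O=C1C=CC2=C[C@@H](O)[C@@H](c3ccc(O)cc3)OC2=C1 | intermediate (not isolated)
11 | epiguibourtinidol-(4β→8)-epicatechin, (2R,3R,4R)-4-[(2R,3R)-2-(3,4-dihydroxyphenyl)-3,5,7-trihydroxychroman-8-yl]-2-(4-hydroxyphenyl)chromane-3,7-diol | Oc1ccc([C@H]2Oc3cc(O)ccc3[C@H](c3c(O)cc(O)c4c3O[C@H](c3ccc(O)c(O)c3)[C@H](O)C4)[C@H]2O)cc1 | target

**Totals**

Total step count: 3. Longest linear sequence: 3 steps (1 and 2 → 5 → 8 → 11).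

**Steps most likely to fail, with fallbacks**

Step 2 is the most likely to fail. The C2=C3 bond is tetrasubstituted and oxygenated, and neither the rate nor the enantioselectivity is known for such a substrate. The fallback sets out from 5 and comes back at 11, and replaces catalyst control by separation of diastereomers made with the chiral-pool partner. Hydrogenate 5 without chiral control over Raney Ni (H2 100 bar, EtOH, 90 °C). This gives the racemic all-cis diol, that is 8 together with its enantiomer (2S,3S,4S)-2-(4-hydroxyphenyl)chromane-3,4,7-triol F5. Condense the racemate with 9 exactly as in step 3. Compound 8 gives 11, and F5 gives the diastereomer ent-epiguibourtinidol-(4α→8)-epicatechin F6, which is removed on Sephadex LH-20 and by C18 HPLC. Half of the upper unit is lost.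

Step 1 is the next most likely to fail. The triphenoxide is a poor aldol partner and a poor Michael acceptor, and H2O2 can degrade unreacted 2 by Dakin oxidation, so the yield may be low. The fallback sets out from 1 and 2 and comes back at 5, and trades the telescoped unprotected cascade for a protected, stepwise sequence. Benzylate the para hydroxyls (BnBr, K2CO3, acetone) to give 1-[4-(benzyloxy)-2-hydroxyphenyl]ethanone F1 and 4-(benzyloxy)benzaldehyde F2. Condense them (KOH, EtOH) to the isolated chalcone (E)-1-[4-(benzyloxy)-2-hydroxyphenyl]-3-[4-(benzyloxy)phenyl]prop-2-en-1-one F3. Oxidise this (H2O2, NaOH, MeOH) to 7-(benzyloxy)-2-[4-(benzyloxy)phenyl]-3-hydroxy-4H-chromen-4-one F4. Hydrogenolysis (H2 1 bar, Pd/C, THF/MeOH) then gives 5.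

Step 3 can also fail. The 5-deoxy cation forms slowly, and 4→6 coupling, self-condensation of 8 and over-addition to oligomers all compete. The fallback sets out from 8 and comes back at 11, and replaces Brønsted-acid ionisation by thiophilic activation under neutral conditions. Heat 8 with phenylmethanethiol in AcOH to give the stable, purifiable thioether (2R,3S,4S)-4-(benzylsulfanyl)-2-(4-hydroxyphenyl)chromane-3,7-diol F7. Treat F7 with AgBF4 in THF at 0 °C in the presence of 9 (4 equiv). This releases the same C4 cation without acid and gives 11 with the same anti (4β) selectivity.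

**Further compounds**

F1 | step 1 | 1-[4-(benzyloxy)-2-hydroxyphenyl]ethanone | CC(=O)c1ccc(OCc2ccccc2)cc1O
F2 | step 1 | 4-(benzyloxy)benzaldehyde | O=Cc1ccc(OCc2ccccc2)cc1
F3 | step 1 | (E)-1-[4-(benzyloxy)-2-hydroxyphenyl]-3-[4-(benzyloxy)phenyl]prop-2-en-1-one | O=C(/C=C/c1ccc(OCc2ccccc2)cc1)c1ccc(OCc2ccccc2)cc1O
F4 | step 1 | 7-(benzyloxy)-2-[4-(benzyloxy)phenyl]-3-hydroxy-4H-chromen-4-one | O=c1c(O)c(-c2ccc(OCc3ccccc3)cc2)oc2cc(OCc3ccccc3)ccc12
F5 | step 2 | (2S,3S,4S)-2-(4-hydroxyphenyl)chromane-3,4,7-triol | Oc1ccc([C@@H]2Oc3cc(O)ccc3[C@H](O)[C@@H]2O)cc1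
F6 | step 2 | ent-epiguibourtinidol-(4α→8)-epicatechin, (2S,3S,4S)-4-[(2R,3R)-2-(3,4-dihydroxyphenyl)-3,5,7-trihydroxychroman-8-yl]-2-(4-hydroxyphenyl)chromane-3,7-diol | Oc1ccc([C@@H]2Oc3cc(O)ccc3[C@@H](c3c(O)cc(O)c4c3O[C@H](c3ccc(O)c(O)c3)[C@H](O)C4)[C@@H]2O)cc1
F7 | step 3 | (2R,3S,4S)-4-(benzylsulfanyl)-2-(4-hydroxyphenyl)chromane-3,7-diol | Oc1ccc([C@H]2Oc3cc(O)ccc3[C@H](SCc3ccccc3)[C@H]2O)cc1
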